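All runs were generated by integration for substances that don't exist; the scatter is artificial.

The pitfall in this flask is to read the share of target off the charges, as if the intermediate took either nucleophile at random. That even-handed case is the zero of the scale. With charges B of first nucleophile and D of second nucleophile, it gives a share of B/(B+D):

65.5%

common to all: solid substrate 0.050 M
- delta: first nucleophile 0.060 M; second nucleophile 0.0475 M; run made earlier
- alpha: first nucleophile 0.14 M; second nucleophile 0.0475 M; run made earlier
- zeta: first nucleophile 0.090 M; second nucleophile 0.095 M; run made earlier
- flask: first nucleophile 0.0900 M; second nucleophile 0.0475 M; time 12 d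

| run | time / d | target / % | other capture product / % | solid substrate / % |
|---|---|---|---|---|
| delta | 2.50 | 34.7 | 3.3 | 0.6 |
| delta | 5.00 | 33.7 | 0.6 | 0 |
| delta | 8.00 | 33.4 | 1.4 | 0 |
| delta | 10.0 | 34.5 | 3.2 | 0.3 |
| delta | 12.0 | 34.7 | 2.1 | 0 |
| delta | 15.0 | 33.5 | 1.6 | 0.4 |
| alpha | 1.04 | 56.7 | 2.5 | 1.9 |
| alpha | 3.00 | 54.8 | 0 | 0 |
| alpha | 5.00 | 54.6 | 1.8 | 0.1 |
| alpha | 8.00 | 57.0 | 0.5 | 0.1 |
| alpha | 12.0 | 55.5 | 2.4 | 0 |
| alpha | 15.0 | 55.4 | 1.5 | 1.7 |
| zeta | 1.25 | 43.4 | 4.7 | 0 |
| zeta | 2.00 | 43.3 | 3.6 | 0 |
| zeta | 4.00 | 40.7 | 4.6 | 1.5 |
| zeta | 8.00 | 44.0 | 4.0 | 0 |
| zeta | 15.0 | 43.2 | 3.7 | 0 |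

(scatter of a reading: 1 percentage point)

1. share of target in target plus other capture product at 20 min
2. share of target in target plus other capture product at 10 h
3. share of target in target plus other capture product at 12 d
4. which of target and other capture product there is more of at 12 d

- solid substrate is a solid; its amount is given per volume of the solution
- what may be going on: solid substrate <-> starting material; second nucleophile + intermediate -> other capture product; starting material -> intermediate; intermediate -> solvolysis product; first nucleophile + intermediate -> target
- at the start none of the solid substrate is in solution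

The decision concerns the next flask: keep the zeta charge of first nucleophile and take half of its second nucleophile, or raise first nucleophile towards the alpha charge. Both capture products come from one intermediate, like two outlets of one tank, so P/Q, target over other capture product, follows the two capture rates. The zeta readings from 1.25 d on, taken as a plateau, give:

P = 42.9%, Q = 4.12%

S = (P/Q)/(B/D) = 11.0

This S, the product ratio divided by the charge ratio, is the selectivity factor, and it measures how far the intermediate departs from the even-handed case. Zeta is the run to read because its first nucleophile charge matches the new flask. Its other capture product also stands higher than in delta and alpha against a scatter of 1 percentage point. Those two runs read 13.3 and 13.0.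

Share at 12 d = SB/(SB+D) = 95.4%

At the alpha charge the same rule gives 97.0%, a gain of 1.6 points in share, so for the share the recipe stands, with target ahead. For 20 min and 10 h the reckoning is this share or slightly above it.

The forecast gives 96%, 95.7% and 95.4% with target ahead, and holds that “dissolution rate does not affect it”.

The flask gives 95.4% at 20 min, 94.8% at 10 h and 94.8% at 12 d, with target ahead, at 44.2% against 2.41%.

    solid substrate ⇌ starting material, rate k1*(cs1 - [starting material]) while solid is left; crystals form when [starting material] > cs1 (solubility = 29.0 mM, k = 8.60 × 10⁻⁵ s⁻¹)
    second nucleophile + intermediate → other capture product (k = 0.530 M⁻¹ s⁻¹)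
    starting material → intermediate (k = 7.30 × 10⁻⁴ s⁻¹)
    intermediate → solvolysis product (k = 0.550 s⁻¹)
    first nucleophile + intermediate → target (k = 5.80 M⁻¹ s⁻¹)

In this flask P/Q comes to 18.3 where SB/D reckoned 20.8, a gap of 0.6 points in share, and at 0.128 d the intermediate goes to solvolysis product 1.2 times as fast as to target, the flask ending with solvolysis product at 53.4% beside target at 44.2%. For the neighbouring flask with 0.22 M of first nucleophile, S gives a share of 98.1%, and that flask stands at 97.9%.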